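**Retrosynthetic overview**
1. Helilupolone ⇒ 3,5-diprenyl acylphloroglucinol + isoprene. Cut one of the two C6–prenyl bonds (new dearomative hydroprenylation, which makes the quaternary carbon).
2. 3,5-Diprenyl acylphloroglucinol ⇒ 2',4',6'-trihydroxydihydrochalcone + two prenyl bromide. Cut both aryl C–prenyl bonds (phenoxide C-alkylation).
3. 2',4',6'-Trihydroxydihydrochalcone ⇒ phloroglucinol + 3-phenylpropanoyl chloride. Cut the aryl–acyl bond (Friedel–Crafts acylation).
4. Ring order: no ring is built. Ring A (six-membered core) is bought as phloroglucinol, takes up the acyl group, then two prenyl groups, then the third, and loses its aromaticity only in the last step. Ring B (phenyl) comes in with the acid chloride.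

Assumption: the SMILES holds no stereocentre and no stereogenic double bond (C6 carries two identical prenyl groups), so helilupolone is achiral, "the single enantiomer given" is the compound itself, and the enol form drawn stands for the rapidly equilibrating β-triketone tautomers.

**Step 1**
Reactants: 1 phloroglucinol (benzene-1,3,5-triol); 2 3-phenylpropanoyl chloride
Product: 3 1-(2,4,6-trihydroxyphenyl)-3-phenylpropan-1-one
Conditions: AlCl3 (3.5 equiv), CH2Cl2/MeNO2, 40 °C, slow addition of 2 (1.0 equiv), 3 h; then ice/dilute aq HCl
Reagents that add atoms: 3-phenylpropanoyl chloride (2), O=C(Cl)CCc1ccccc1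
Why: Friedel–Crafts acylation, in which the AlCl3-activated acid chloride is taken up by the very electron-rich ring of 1 faster than it can close on its own phenyl ring to 1-indanone, and the chelated aryl ketone formed is deactivated so that acylation stops after one acyl group; no stereocentre is formed.

**Step 2**
Reactants: 3 1-(2,4,6-trihydroxyphenyl)-3-phenylpropan-1-one; 4 prenyl bromide (1-bromo-3-methylbut-2-ene)
Product: 6 1-[2,4,6-trihydroxy-3,5-bis(3-methylbut-2-enyl)phenyl]-3-phenylpropan-1-one, via monoprenyl ketone 5 (not isolated)
Conditions: 4 (2.05 equiv), KOH (2.1 equiv), H2O, Ar, 0 °C to rt, 3 h; then cold dilute aq HCl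
Reagents that add atoms: prenyl bromide (4), CC(C)=CCBr
Why: Phenoxide C-alkylation (SN2) in water, where hydrogen bonding of the solvent to the phenoxide oxygens steers the soft allylic bromide to the two free ring carbons C3 and C5, the standard way to deoxyhumulone-type 3,5-diprenyl acylphloroglucinols; no stereocentre is formed.

**Step 3**
Reactants: 6 1-[2,4,6-trihydroxy-3,5-bis(3-methylbut-2-enyl)phenyl]-3-phenylpropan-1-one; 7 isoprene (2-methylbuta-1,3-diene)
Product: 8 helilupolone [3,5-dihydroxy-4,6,6-tris(3-methylbut-2-enyl)-2-(3-phenylpropanoyl)cyclohexa-2,4-dien-1-one]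
Conditions: 7 (2 equiv), Pd2(dba)3·CHCl3 (2.5 mol %), dppp [1,3-bis(diphenylphosphino)propane] (6 mol %), PhCO2H (10 mol %), degassed THF, sealed tube, Ar, 50 °C, 16 h
Reagents that add atoms: isoprene (7), C=CC(C)=C
Why: Proposed new method: dearomative hydroprenylation of an acylphloroglucinol by isoprene under proton-coupled palladium catalysis, in which dppp-ligated zerovalent palladium binds the less substituted C3=C4 bond of 7, the acidic OH of 6 (relayed by PhCO2H) puts a proton on the free isopropenyl terminus C1 to give the cationic 1,1-dimethyl-π-allyl complex of divalent palladium paired to the phenoxide of 6, and this soft, bulky carbon nucleophile attacks the unsubstituted CH2 terminus through ring carbon C3 (C3 and C5 are equivalent), which forms the quaternary carbon, breaks the aromaticity of ring A and gives back zerovalent palladium without any co-product; O-prenylation is undone by re-ionisation, the chelating ligand leaves no site for a second diene (no telomerisation), the more acidic product gives a weaker nucleophile (little fourth prenylation), the new quaternary carbon bears two identical prenyl groups so no stereocentre arises, and the closest known reaction types are the palladium-catalysed hydroalkylation of 1,3-dienes by 1,3-dicarbonyl pronucleophiles, the palladium hydride prenylation of indoles and oxindoles by isoprene and the Tsuji–Trost allylic dearomatisation of phenols, none of them shown on an acylphloroglucinol or for a lupulone-type gem-diprenyl carbon.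

**Compound list**
1 | phloroglucinol (benzene-1,3,5-triol) | Oc1cc(O)cc(O)c1 | starting material
2 | 3-phenylpropanoyl chloride (hydrocinnamoyl chloride) | O=C(Cl)CCc1ccccc1 | starting material
3 | 1-(2,4,6-trihydroxyphenyl)-3-phenylpropan-1-one (2',4',6'-trihydroxydihydrochalcone) | O=C(CCc1ccccc1)c1c(O)cc(O)cc1O | intermediate
4 | prenyl bromide (1-bromo-3-methylbut-2-ene) | CC(C)=CCBr | starting material
5 | 1-[2,4,6-trihydroxy-3-(3-methylbut-2-enyl)phenyl]-3-phenylpropan-1-one (monoprenyl ketone, not isolated) | CC(C)=CCc1c(O)cc(O)c(C(=O)CCc2ccccc2)c1O | intermediate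
6 | 1-[2,4,6-trihydroxy-3,5-bis(3-methylbut-2-enyl)phenyl]-3-phenylpropan-1-one | CC(C)=CCc1c(O)c(CC=C(C)C)c(O)c(C(=O)CCc2ccccc2)c1O | intermediate
7 | isoprene (2-methylbuta-1,3-diene) | C=CC(C)=C | starting material
8 | helilupolone, 3,5-dihydroxy-4,6,6-tris(3-methylbut-2-enyl)-2-(3-phenylpropanoyl)cyclohexa-2,4-dien-1-one (achiral) | CC(C)=CCC1=C(O)C(CC=C(C)C)(CC=C(C)C)C(=O)C(C(=O)CCc2ccccc2)=C1O | target

**Total step count:** 3. **Longest linear sequence:** 3 (1 → 3 → 6 → 8).

**Three steps most likely to fail**

Step 3 (the proposed new step, highest risk).
- Proton delivery to C4 of isoprene would give the 2-methylbut-2-enyl isomer.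
- Diene telomerisation or a fourth prenylation could compete.
- The driving force is modest, because ring A gives up its aromaticity and the addition costs entropy.

The fallback uses known chemistry. It sets out from 6 and comes back at 8. It is the classical alkylative dearomatisation used for lupulones: the phenoxide of 6 (NaOMe, MeOH, 0 °C, Ar) attacks prenyl bromide 4 (1.1 equiv) through ring carbon C3 in a stoichiometric SN2 reaction without any catalyst, followed by cold dilute acid and crystallisation from hexane. This way makes no compound that the compound list does not hold (F0).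

Step 2. Solvolysis of prenyl bromide in aqueous base, chroman formation from the ortho-prenylphenol on acidic work-up, and mono/di/tri mixtures that are hard to separate can spoil the yield. Any over-alkylated material is 8 itself and is kept. The fallback sets out from 3 and comes back at 6, and uses allyl as a robust stand-in for prenyl. Allyl bromide (2.05 equiv) and KOH in water at 0 °C give 1-(3,5-diallyl-2,4,6-trihydroxyphenyl)-3-phenylpropan-1-one F3, by way of 1-(3-allyl-2,4,6-trihydroxyphenyl)-3-phenylpropan-1-one F2, and the acid-stable F3 can be purified. Double cross-metathesis follows, with excess 2-methylbut-2-ene and second-generation Grubbs catalyst RuCl2(=CHPh)(PCy3)(SIMes) (5 mol %) in CH2Cl2 at 40 °C. It runs by way of 1-[3-allyl-2,4,6-trihydroxy-5-(3-methylbut-2-enyl)phenyl]-3-phenylpropan-1-one F4 and turns both allyl groups into prenyl groups to give 6.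

Step 1. AlCl3 can cyclise 2 to 1-indanone, and some diacylation or O-acylation can occur. The fallback sets out from 1 and comes back at 3, and changes the electrophile to a nitrilium species that can neither cyclise readily nor react twice. It is a Houben–Hoesch reaction of 1 with 3-phenylpropanenitrile (ZnCl2, dry HCl gas, Et2O, 0 °C), which precipitates 1-(2,4,6-trihydroxyphenyl)-3-phenylpropan-1-imine hydrochloride F1. Boiling water hydrolyses F1 to 3.

**Further compounds**
F1 | step 1 | 1-(2,4,6-trihydroxyphenyl)-3-phenylpropan-1-imine hydrochloride | Cl.N=C(CCc1ccccc1)c1c(O)cc(O)cc1O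
F2 | step 2 | 1-(3-allyl-2,4,6-trihydroxyphenyl)-3-phenylpropan-1-one | C=CCc1c(O)cc(O)c(C(=O)CCc2ccccc2)c1O
F3 | step 2 | 1-(3,5-diallyl-2,4,6-trihydroxyphenyl)-3-phenylpropan-1-one | C=CCc1c(O)c(CC=C)c(O)c(C(=O)CCc2ccccc2)c1O
F4 | step 2 | 1-[3-allyl-2,4,6-trihydroxy-5-(3-methylbut-2-enyl)phenyl]-3-phenylpropan-1-one | C=CCc1c(O)c(CC=C(C)C)c(O)c(C(=O)CCc2ccccc2)c1O
F0 | step 3 | none | none
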